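Ring A is fully substituted: oxygen at C5 and C7, prenyl groups at C6 and C8, and the C4a–C8a edge shared with pyranone ring C. This alternating pattern is exactly what a vinylketene and a siloxyalkyne assemble, so ring A is disconnected to a ring C acyl diazo compound and an oxygenated alkyne. One photochemical–thermal operation forms C8–C8a, C5–C6, C7–C8 and C4a–C5 and fixes every ring A substituent. The precursor is a 5-aryl-4-pyranone carrying a 2-diazo-5-methylhex-4-enoyl group at pyranone C2; ring B is masked as its bis(triisopropylsilyl) ether, so a single fluoride treatment after the annulation frees all three silylated phenols without acid.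

Key step: step 10

Remark on the chemistry: ethyl 4-methylpent-3-enoate (14) is taken to be a catalogue compound; carbinol 10 and the transient species 12, 19 and 21 are racemic, which is immaterial because 11, 13, 22 and 23 contain no stereocentre.

Step 1
Reactants: 1 kojic acid (5-hydroxy-2-(hydroxymethyl)-4H-pyran-4-one)
Product: 2 6-(hydroxymethyl)-4-oxo-4H-pyran-3-yl trifluoromethanesulfonate
Conditions: PhNTf2, Et3N, DMF, 0 °C → rt
Reagents that add atoms: N-phenylbis(trifluoromethanesulfonimide), O=S(=O)(N(c1ccccc1)S(=O)(=O)C(F)(F)F)C(F)(F)F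
Why: Chemoselective O-triflation: the enolic C5 hydroxyl is far more acidic than the primary alcohol, so only its ammonium salt should be sulfonylated by the mild triflyl donor.

Step 2
Reactants: 3 4-bromoresorcinol (4-bromobenzene-1,3-diol)
Product: 4 1-bromo-2,4-bis(triisopropylsilyloxy)benzene
Conditions: i-Pr3SiCl, imidazole, DMF, rt → 40 °C
Reagents that add atoms: chlorotriisopropylsilane, CC(C)[Si](Cl)(C(C)C)C(C)C
Why: Imidazole-promoted silyl ether formation on both phenols; the bulky triisopropylsilyl ethers are chosen because they should withstand aqueous phosphate, a Grignard reagent and amide bases later on.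

Step 3
Reactants: 4 1-bromo-2,4-bis(triisopropylsilyloxy)benzene
Product: 5 2-[2,4-bis(triisopropylsilyloxy)phenyl]-4,4,5,5-tetramethyl-1,3,2-dioxaborolane
Conditions: B2pin2, PdCl2(dppf), KOAc, 1,4-dioxane, 90 °C
Reagents that add atoms: bis(pinacolato)diboron, CC1(C)OB(OC1(C)C)B1OC(C)(C)C(C)(C)O1
Why: Miyaura borylation: zerovalent palladium inserts into the C–Br bond and acetate mediates boryl transfer, which leaves the silyl ethers untouched and avoids an ortho-lithiated aryl silyl ether prone to O-to-C silyl migration.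

Step 4
Reactants: 2 6-(hydroxymethyl)-4-oxo-4H-pyran-3-yl trifluoromethanesulfonate; 5 2-[2,4-bis(triisopropylsilyloxy)phenyl]-4,4,5,5-tetramethyl-1,3,2-dioxaborolane
Product: 6 5-[2,4-bis(triisopropylsilyloxy)phenyl]-2-(hydroxymethyl)-4H-pyran-4-one
Conditions: Pd(OAc)2, SPhos, K3PO4, THF–H2O, 50 °C
Reagents that add atoms: none
Why: Suzuki–Miyaura coupling: the electron-poor enol triflate should add readily to zerovalent palladium, SPhos accommodates the ortho-silyloxy boronate, and phosphate at 50 °C is mild towards the triflate, the free alcohol and the silyl ethers.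

Step 5
Reactants: 6 5-[2,4-bis(triisopropylsilyloxy)phenyl]-2-(hydroxymethyl)-4H-pyran-4-one
Product: 7 5-[2,4-bis(triisopropylsilyloxy)phenyl]-4-oxo-4H-pyran-2-carbaldehyde
Conditions: Dess–Martin periodinane, CH2Cl2, 0 °C → rt
Reagents that add atoms: none
Why: Dess–Martin oxidation stops at the aldehyde under neutral anhydrous conditions that should not affect the pyranone or the aryl silyl ethers.

Step 6
Reactants: 7 5-[2,4-bis(triisopropylsilyloxy)phenyl]-4-oxo-4H-pyran-2-carbaldehyde; 8 5-bromo-2-methylpent-2-ene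
Product: 10 5-[2,4-bis(triisopropylsilyloxy)phenyl]-2-(1-hydroxy-5-methylhex-4-en-1-yl)-4H-pyran-4-one, via homoprenylmagnesium bromide 9 (not isolated)
Conditions: Mg, THF, rt; then 7, THF, −78 °C; H2O work-up
Reagents that add atoms: none
Why: Grignard addition: at −78 °C the aldehyde is far more electrophilic than the vinylogous-ester carbonyl or C6 of the pyranone, so 1,2-addition should give the carbinol as a racemate whose stereocentre is erased in step 7.

Step 7
Reactants: 10 5-[2,4-bis(triisopropylsilyloxy)phenyl]-2-(1-hydroxy-5-methylhex-4-en-1-yl)-4H-pyran-4-one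
Product: 11 5-[2,4-bis(triisopropylsilyloxy)phenyl]-2-(5-methylhex-4-enoyl)-4H-pyran-4-one
Conditions: Dess–Martin periodinane, CH2Cl2, rt
Reagents that add atoms: none
Why: Dess–Martin oxidation of the activated secondary alcohol to the ketone, to which the trisubstituted alkene and the silyl ethers are inert.

Step 8
Reactants: 11 5-[2,4-bis(triisopropylsilyloxy)phenyl]-2-(5-methylhex-4-enoyl)-4H-pyran-4-one
Product: 13 1-{5-[2,4-bis(triisopropylsilyloxy)phenyl]-4-oxo-4H-pyran-2-yl}-2-diazo-5-methylhex-4-en-1-one, via trifluoroacetyl diketone 12 (not isolated)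
Conditions: LiN(SiMe3)2, THF, −78 °C; CF3CO2CH2CF3, −78 °C; then MsN3, Et3N, H2O, MeCN, rt
Reagents that add atoms: methanesulfonyl azide, CS(=O)(=O)N=[N+]=[N-]
Why: Detrifluoroacetylative diazo transfer (Danheiser protocol): the only enolisable position, the methylene next to the ketone, is C-trifluoroacetylated through its lithium enolate, and the resulting 1,3-diketone should accept the diazo group from the sulfonyl azide with loss of the trifluoroacetyl group as its N-sulfonyl amide.

Step 9
Reactants: 14 ethyl 4-methylpent-3-enoate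
Product: 17 triisopropyl[(5-methylhex-4-en-1-yn-1-yl)oxy]silane, via lithium dibromoenolate 15 (not isolated), via lithium ynolate 16 (not isolated)
Conditions: CH2Br2, lithium 2,2,6,6-tetramethylpiperidide, THF, −78 °C; then n-BuLi, −78 °C → rt; then i-Pr3SiCl, −78 °C → rt
Reagents that add atoms: dibromomethane, BrCBr; chlorotriisopropylsilane, CC(C)[Si](Cl)(C(C)C)C(C)C
Why: Kowalski ester homologation: LiCHBr2 adds to the ester, the derived dibromoenolate undergoes bromine–lithium exchange and 1,2-shift to the ynolate, and the bulky silyl chloride should trap it on oxygen, so the prenyl group ends on the alkyne carbon remote from oxygen.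

Step 10
Reactants: 13 1-{5-[2,4-bis(triisopropylsilyloxy)phenyl]-4-oxo-4H-pyran-2-yl}-2-diazo-5-methylhex-4-en-1-one; 17 triisopropyl[(5-methylhex-4-en-1-yn-1-yl)oxy]silane
Product: 22 3-[2,4-bis(triisopropylsilyloxy)phenyl]-5-hydroxy-6,8-bis(3-methylbut-2-en-1-yl)-7-(triisopropylsilyloxy)-4H-chromen-4-one, via vinylketene 18 (not isolated), via siloxycyclobutenone 19 (not isolated), via dienylketene 20 (not isolated), via cyclohexadienone 21 (not isolated)
Conditions: 17 (2 equiv), hν (365 nm), degassed ClCH2CH2Cl, 20 °C; then 80 °C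
Reagents that add atoms: none
Why: Light absorbed by the diazo ketone expels N2 with 1,2-shift of the pyranon-2-yl group (photochemical Wolff rearrangement, C8–C8a) to give vinylketene 18, whose carbonyl carbon is attacked by the prenyl-bearing carbon of the siloxyalkyne in a [2+2] cycloaddition (C5–C6 and C7–C8) that gives cyclobutenone 19. On warming, 19 opens by conrotatory 4π electrocyclic cleavage to dienylketene 20, and ring A, a six-membered carbocycle, is closed by thermal disrotatory 6π electrocyclisation of the ketene carbon onto pyranone C3 (C4a–C5); enolisation of 21 then gives the phenol, hydrogen-bonded to the C4 carbonyl. The closest known reaction type is the second-generation Danheiser benzannulation of aryl, heteroaryl and alkenyl α-diazo ketones with siloxyalkynes. No stereocentre survives: the quaternary carbon of 19 and C4a of 21 are transient, and because ring-opening of 19 is reversible both alkene geometries of 20 should drain through the one that can cyclise. Regiochemistry rests on the polarisation of the siloxyalkyne, whose carbon remote from oxygen is the nucleophile, so its prenyl group ends at C6 between the two oxygens and the silyloxy carbon bonds to the former diazo carbon (C8). The Wolff shift must outpace hydrogen migration from the allylic CH2 on the diazo carbon; the compact sp2 migrating group, which lets the s-Z conformer be populated, and direct long-wavelength irradiation, which avoids a free triplet carbene and does not excite the pyranone, are expected to favour it, while excess alkyne intercepts the ketene before it can acylate the product phenol.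

Step 11
Reactants: 22 3-[2,4-bis(triisopropylsilyloxy)phenyl]-5-hydroxy-6,8-bis(3-methylbut-2-en-1-yl)-7-(triisopropylsilyloxy)-4H-chromen-4-one
Product: 23 3-(2,4-dihydroxyphenyl)-5,7-dihydroxy-6,8-bis(3-methylbut-2-en-1-yl)-4H-chromen-4-one (target)
Conditions: n-Bu4NF, AcOH, THF, 0 °C
Reagents that add atoms: none
Why: Fluoride-driven cleavage of all three aryl silyl ethers (Si–F bond formation) buffered with acetic acid, so that neither acid strong enough to cyclise the ortho-prenyl phenols to chromans nor base strong enough to open the pyranone is present.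

Compound list
1 | kojic acid, 5-hydroxy-2-(hydroxymethyl)-4H-pyran-4-one | OCc1cc(=O)c(O)co1 | starting material
2 | 6-(hydroxymethyl)-4-oxo-4H-pyran-3-yl trifluoromethanesulfonate | OCc1cc(=O)c(OS(=O)(=O)C(F)(F)F)co1 | intermediate
3 | 4-bromoresorcinol | Oc1ccc(Br)c(O)c1 | starting material
4 | 1-bromo-2,4-bis(triisopropylsilyloxy)benzene | CC(C)[Si](Oc1ccc(Br)c(O[Si](C(C)C)(C(C)C)C(C)C)c1)(C(C)C)C(C)C | intermediate
5 | 2-[2,4-bis(triisopropylsilyloxy)phenyl]-4,4,5,5-tetramethyl-1,3,2-dioxaborolane | CC(C)[Si](Oc1ccc(B2OC(C)(C)C(C)(C)O2)c(O[Si](C(C)C)(C(C)C)C(C)C)c1)(C(C)C)C(C)C | intermediate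
6 | 5-[2,4-bis(triisopropylsilyloxy)phenyl]-2-(hydroxymethyl)-4H-pyran-4-one | OCc1cc(=O)c(-c2ccc(O[Si](C(C)C)(C(C)C)C(C)C)cc2O[Si](C(C)C)(C(C)C)C(C)C)co1 | intermediate
7 | 5-[2,4-bis(triisopropylsilyloxy)phenyl]-4-oxo-4H-pyran-2-carbaldehyde | O=Cc1cc(=O)c(-c2ccc(O[Si](C(C)C)(C(C)C)C(C)C)cc2O[Si](C(C)C)(C(C)C)C(C)C)co1 | intermediate
8 | 5-bromo-2-methylpent-2-ene | CC(C)=CCCBr | starting material
9 | (4-methylpent-3-en-1-yl)magnesium bromide (homoprenylmagnesium bromide) | CC(C)=CCC[Mg]Br | intermediate (not isolated)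
10 | 5-[2,4-bis(triisopropylsilyloxy)phenyl]-2-(1-hydroxy-5-methylhex-4-en-1-yl)-4H-pyran-4-one (racemic) | CC(C)=CCCC(O)c1cc(=O)c(-c2ccc(O[Si](C(C)C)(C(C)C)C(C)C)cc2O[Si](C(C)C)(C(C)C)C(C)C)co1 | intermediate
11 | 5-[2,4-bis(triisopropylsilyloxy)phenyl]-2-(5-methylhex-4-enoyl)-4H-pyran-4-one | CC(C)=CCCC(=O)c1cc(=O)c(-c2ccc(O[Si](C(C)C)(C(C)C)C(C)C)cc2O[Si](C(C)C)(C(C)C)C(C)C)co1 | intermediate
12 | 1-{5-[2,4-bis(triisopropylsilyloxy)phenyl]-4-oxo-4H-pyran-2-yl}-4,4,4-trifluoro-2-(3-methylbut-2-en-1-yl)butane-1,3-dione (racemic, present as its enolate) | CC(C)=CCC(C(=O)C(F)(F)F)C(=O)c1cc(=O)c(-c2ccc(O[Si](C(C)C)(C(C)C)C(C)C)cc2O[Si](C(C)C)(C(C)C)C(C)C)co1 | intermediate (not isolated)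
13 | 1-{5-[2,4-bis(triisopropylsilyloxy)phenyl]-4-oxo-4H-pyran-2-yl}-2-diazo-5-methylhex-4-en-1-one | CC(C)=CCC(=[N+]=[N-])C(=O)c1cc(=O)c(-c2ccc(O[Si](C(C)C)(C(C)C)C(C)C)cc2O[Si](C(C)C)(C(C)C)C(C)C)co1 | intermediate
14 | ethyl 4-methylpent-3-enoate | CCOC(=O)CC=C(C)C | starting material
15 | lithium 1,1-dibromo-5-methylhexa-1,4-dien-2-olate | [Li+].[O-]C(CC=C(C)C)=C(Br)Br | intermediate (not isolated)
16 | lithium 5-methylhex-4-en-1-yn-1-olate | [Li+].[O-]C#CCC=C(C)C | intermediate (not isolated)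
17 | triisopropyl[(5-methylhex-4-en-1-yn-1-yl)oxy]silane | CC(C)=CCC#CO[Si](C(C)C)(C(C)C)C(C)C | intermediate
18 | 2-{5-[2,4-bis(triisopropylsilyloxy)phenyl]-4-oxo-4H-pyran-2-yl}-5-methylhexa-1,4-dien-1-one (vinylketene) | CC(C)=CCC(=C=O)c1cc(=O)c(-c2ccc(O[Si](C(C)C)(C(C)C)C(C)C)cc2O[Si](C(C)C)(C(C)C)C(C)C)co1 | intermediate (not isolated)
19 | 4-{5-[2,4-bis(triisopropylsilyloxy)phenyl]-4-oxo-4H-pyran-2-yl}-2,4-bis(3-methylbut-2-en-1-yl)-3-(triisopropylsilyloxy)cyclobut-2-en-1-one (racemic) | CC(C)=CCC1=C(O[Si](C(C)C)(C(C)C)C(C)C)C(CC=C(C)C)(c2cc(=O)c(-c3ccc(O[Si](C(C)C)(C(C)C)C(C)C)cc3O[Si](C(C)C)(C(C)C)C(C)C)co2)C1=O | intermediate (not isolated)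
20 | 4-{5-[2,4-bis(triisopropylsilyloxy)phenyl]-4-oxo-4H-pyran-2-yl}-7-methyl-2-(3-methylbut-2-en-1-yl)-3-(triisopropylsilyloxy)octa-1,3,6-trien-1-one, the isomer with ketene and pyranone on the same side of the C3=C4 bond | CC(C)=CCC(=C=O)/C(O[Si](C(C)C)(C(C)C)C(C)C)=C(/CC=C(C)C)c1cc(=O)c(-c2ccc(O[Si](C(C)C)(C(C)C)C(C)C)cc2O[Si](C(C)C)(C(C)C)C(C)C)co1 | intermediate (not isolated)
21 | 3-[2,4-bis(triisopropylsilyloxy)phenyl]-6,8-bis(3-methylbut-2-en-1-yl)-7-(triisopropylsilyloxy)-4aH-chromene-4,5-dione (racemic) | CC(C)=CCC1=C(O[Si](C(C)C)(C(C)C)C(C)C)C(CC=C(C)C)=C2OC=C(c3ccc(O[Si](C(C)C)(C(C)C)C(C)C)cc3O[Si](C(C)C)(C(C)C)C(C)C)C(=O)C2C1=O | intermediate (not isolated)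
22 | 3-[2,4-bis(triisopropylsilyloxy)phenyl]-5-hydroxy-6,8-bis(3-methylbut-2-en-1-yl)-7-(triisopropylsilyloxy)-4H-chromen-4-one | CC(C)=CCc1c(O[Si](C(C)C)(C(C)C)C(C)C)c(CC=C(C)C)c2occ(-c3ccc(O[Si](C(C)C)(C(C)C)C(C)C)cc3O[Si](C(C)C)(C(C)C)C(C)C)c(=O)c2c1O | intermediate
23 | 3-(2,4-dihydroxyphenyl)-5,7-dihydroxy-6,8-bis(3-methylbut-2-en-1-yl)-4H-chromen-4-one | CC(C)=CCc1c(O)c(CC=C(C)C)c2occ(-c3ccc(O)cc3O)c(=O)c2c1O | target

Total step count: 11.
Longest linear sequence: 9 steps (3 → 4 → 5 → 6 → 7 → 10 → 11 → 13 → 22 → 23; steps 2, 3, 4, 5, 6, 7, 8, 10, 11).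

Steps most likely to fail

1. Step 10. Hydrogen migration from the allylic CH2 on the diazo carbon may outrun the Wolff shift. The pyranone may also be degraded by light, or the dienylketene diverted before it cyclises. The fallback removes the substituent from the diazo carbon and brings the C8 prenyl group in afterwards; it sets out from 7 and returns at 22. Pinnick oxidation of 7 (NaClO2, NaH2PO4, 2-methylbut-2-ene, t-BuOH–H2O) should give 5-[2,4-bis(triisopropylsilyloxy)phenyl]-4-oxo-4H-pyran-2-carboxylic acid F1. Oxalyl chloride with catalytic DMF converts it into 5-[2,4-bis(triisopropylsilyloxy)phenyl]-4-oxo-4H-pyran-2-carbonyl chloride F2, and Me3SiCHN2 (MeCN–THF, 0 °C) into the diazomethyl ketone 5-[2,4-bis(triisopropylsilyloxy)phenyl]-2-(2-diazoacetyl)-4H-pyran-4-one F3, which has no migrating hydrogen beside the carbene centre. Irradiation of F3 with 17 under the conditions of step 10 should give 3-[2,4-bis(triisopropylsilyloxy)phenyl]-5-hydroxy-6-(3-methylbut-2-en-1-yl)-7-(triisopropylsilyloxy)-4H-chromen-4-one F4. Mitsunobu etherification of its C5 hydroxyl (3-methylbut-2-en-1-ol, PPh3, diisopropyl azodicarboxylate, THF) gives 3-[2,4-bis(triisopropylsilyloxy)phenyl]-6-(3-methylbut-2-en-1-yl)-5-(3-methylbut-2-en-1-yloxy)-7-(triisopropylsilyloxy)-4H-chromen-4-one F5. Both positions ortho to the C5 oxygen are blocked, so warming F5 with Eu(fod)3 (the tris(heptafluorodimethyloctanedionate) of trivalent europium) in chlorobenzene should trigger a para-Claisen–Cope rearrangement, first to C6 and then on to C8, and deliver 22.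

2. Step 9. The doubly activated CH2 of the β,γ-unsaturated ester may be deprotonated, or the alkene moved into conjugation, instead of the carbenoid adding to the ester carbonyl. The fallback delivers the ynolate oxygen by oxidation of an acetylide; it sets out from 14 and returns at 16. Reduction of 14 with i-Bu2AlH (CH2Cl2, −78 °C) should give 4-methylpent-3-enal F6, and CBr4/PPh3 (CH2Cl2, 0 °C) the dibromoalkene 1,1-dibromo-5-methylhexa-1,4-diene F7. n-BuLi (2 equiv, THF, −78 °C) converts F7 into (5-methylhex-4-en-1-yn-1-yl)lithium F8, which is oxidised in the same flask with LiOOt-Bu (from t-BuOOH and LiN(SiMe3)2) to ynolate 16; silylation as in step 9 then gives 17.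

3. Step 4. Hydroxide may cleave the electron-poor enol triflate, and the electron-rich ortho-silyloxy boronate may lose boron, before transmetalation takes place. The fallback is a base-free and water-free Stille coupling; it sets out from 4 and returns at 6. Stannylation of 4 (Me3SnSnMe3, Pd(PPh3)4, toluene, 100 °C) should give [2,4-bis(triisopropylsilyloxy)phenyl]trimethylstannane F9. Coupling of F9 with triflate 2 (Pd(PPh3)4, LiCl, CuI, DMF, 60 °C) gives 6.

Further compounds
F1 | step 10 | 5-[2,4-bis(triisopropylsilyloxy)phenyl]-4-oxo-4H-pyran-2-carboxylic acid | OC(=O)c1cc(=O)c(-c2ccc(O[Si](C(C)C)(C(C)C)C(C)C)cc2O[Si](C(C)C)(C(C)C)C(C)C)co1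
F2 | step 10 | 5-[2,4-bis(triisopropylsilyloxy)phenyl]-4-oxo-4H-pyran-2-carbonyl chloride | ClC(=O)c1cc(=O)c(-c2ccc(O[Si](C(C)C)(C(C)C)C(C)C)cc2O[Si](C(C)C)(C(C)C)C(C)C)co1
F3 | step 10 | 5-[2,4-bis(triisopropylsilyloxy)phenyl]-2-(2-diazoacetyl)-4H-pyran-4-one | [N-]=[N+]=CC(=O)c1cc(=O)c(-c2ccc(O[Si](C(C)C)(C(C)C)C(C)C)cc2O[Si](C(C)C)(C(C)C)C(C)C)co1
F4 | step 10 | 3-[2,4-bis(triisopropylsilyloxy)phenyl]-5-hydroxy-6-(3-methylbut-2-en-1-yl)-7-(triisopropylsilyloxy)-4H-chromen-4-one | CC(C)=CCc1c(O[Si](C(C)C)(C(C)C)C(C)C)cc2occ(-c3ccc(O[Si](C(C)C)(C(C)C)C(C)C)cc3O[Si](C(C)C)(C(C)C)C(C)C)c(=O)c2c1O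
F5 | step 10 | 3-[2,4-bis(triisopropylsilyloxy)phenyl]-6-(3-methylbut-2-en-1-yl)-5-(3-methylbut-2-en-1-yloxy)-7-(triisopropylsilyloxy)-4H-chromen-4-one | CC(C)=CCOc1c(CC=C(C)C)c(O[Si](C(C)C)(C(C)C)C(C)C)cc2occ(-c3ccc(O[Si](C(C)C)(C(C)C)C(C)C)cc3O[Si](C(C)C)(C(C)C)C(C)C)c(=O)c12
F6 | step 9 | 4-methylpent-3-enal | CC(C)=CCC=O
F7 | step 9 | 1,1-dibromo-5-methylhexa-1,4-diene | CC(C)=CCC=C(Br)Br
F8 | step 9 | (5-methylhex-4-en-1-yn-1-yl)lithium | [Li]C#CCC=C(C)C
F9 | step 4 | [2,4-bis(triisopropylsilyloxy)phenyl]trimethylstannane | C[Sn](C)(C)c1ccc(O[Si](C(C)C)(C(C)C)C(C)C)cc1O[Si](C(C)C)(C(C)C)C(C)C
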